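**Retrosynthetic overview**
- The target comes from a fully protected (2R,3S)-3-(flavon-8-yl)flavanone by one final operation that removes five benzyl ethers and the trichloroethyl group of a protected sulfate.
- Flavanone ring C is the last ring formed: its O1–C2 bond is closed by a catalytic enantioselective oxa-Michael addition of an α-(flavon-8-yl)-2'-hydroxychalcone (C2 set by the catalyst, C3 by equilibration to trans).
- The chalcone comes from Knoevenagel condensation of a deoxybenzoin with 4-(benzyloxy)benzaldehyde; the deoxybenzoin (C3–C8'' bond) comes from Pd-catalysed α-arylation of a protected phloracetophenone with an 8-iodoapigenin ether.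
- The flavone rings are taken intact from apigenin; its 7-OH is singled out at the start as a MOM ether and exchanged for the protected sulfate before ring closure.

Assumption: the target is taken as the free hydrogen sulfate as drawn (made from its ammonium salt in the last step and kept cold); the hindered C3–C8'' bond gives NMR rotamers, not a further stereo-element.

**Step 1**
Reactants: 1 apigenin
Product: 2 5-hydroxy-2-(4-hydroxyphenyl)-7-(methoxymethoxy)-4H-chromen-4-one
Conditions: MOMCl (1.05 equiv), iPr2NEt (1.1 equiv), DMF, −10 to 0 °C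
Reagents that add atoms: chloromethyl methyl ether, COCCl
Why: Williamson-type O-alkylation; the 7-OH (para to the C4 carbonyl) is the most acidic phenol and the only one appreciably ionised by the hindered amine, the 4'-OH is less acidic and the 5-OH is hydrogen-bonded to the carbonyl, so one equivalent of MOMCl gives mainly the 7-ether (bis-ether and recovered 1 are separated).

**Step 2**
Reactants: 2 5-hydroxy-2-(4-hydroxyphenyl)-7-(methoxymethoxy)-4H-chromen-4-one
Product: 3 5-(benzyloxy)-2-[4-(benzyloxy)phenyl]-7-(methoxymethoxy)-4H-chromen-4-one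
Conditions: BnBr (2.6 equiv), K2CO3 (3 equiv), DMF, 80 °C
Reagents that add atoms: benzyl bromide, BrCc1ccccc1
Why: Williamson etherification under forcing conditions alkylates both the 4'-OH and the chelated 5-OH, while the MOM acetal is inert to base.

**Step 3**
Reactants: 3 5-(benzyloxy)-2-[4-(benzyloxy)phenyl]-7-(methoxymethoxy)-4H-chromen-4-one
Product: 4 5-(benzyloxy)-2-[4-(benzyloxy)phenyl]-8-iodo-7-(methoxymethoxy)-4H-chromen-4-one
Conditions: BnMe3N ICl2 (1.2 equiv), CaCO3, CH2Cl2–MeOH, rt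
Reagents that add atoms: benzyltrimethylammonium dichloroiodate, C[N+](C)(C)Cc1ccccc1.Cl[I-]Cl
Why: Electrophilic aromatic iodination; with every phenol alkylated, C8 (para to the 5-alkoxy group, ortho to O7 and O1) is the most nucleophilic position of a 5,7-dialkoxyflavone, and CaCO3 buffers the HCl so the MOM acetal survives.

**Step 4**
Reactants: 5 1-(2,4,6-trihydroxyphenyl)ethan-1-one (phloracetophenone)
Product: 6 1-[2,4-bis(benzyloxy)-6-hydroxyphenyl]ethan-1-one
Conditions: BnBr (2.05 equiv), K2CO3 (2.2 equiv), DMF, 0 °C to rt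
Reagents that add atoms: benzyl bromide, BrCc1ccccc1
Why: Williamson etherification; the 4-OH and one ortho-OH are benzylated, while the remaining ortho-OH is hydrogen-bonded to the acetyl carbonyl and stays free.

**Step 5**
Reactants: 6 1-[2,4-bis(benzyloxy)-6-hydroxyphenyl]ethan-1-one
Product: 7 1-[2,4-bis(benzyloxy)-6-(methoxymethoxy)phenyl]ethan-1-one
Conditions: NaH (1.2 equiv), MOMCl (1.2 equiv), DMF, 0 °C
Reagents that add atoms: chloromethyl methyl ether, COCCl
Why: Williamson etherification of the sodium phenoxide; full deprotonation with NaH overcomes the chelation, and masking this oxygen prevents any ring closure before the stereo-defining step.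

**Step 6**
Reactants: 7 1-[2,4-bis(benzyloxy)-6-(methoxymethoxy)phenyl]ethan-1-one; 4 5-(benzyloxy)-2-[4-(benzyloxy)phenyl]-8-iodo-7-(methoxymethoxy)-4H-chromen-4-one
Product: 8 5-(benzyloxy)-2-[4-(benzyloxy)phenyl]-8-{2-[2,4-bis(benzyloxy)-6-(methoxymethoxy)phenyl]-2-oxoethyl}-7-(methoxymethoxy)-4H-chromen-4-one
Conditions: 7 (1.3 equiv), Pd2(dba)3 (2.5 mol%), XPhos (6 mol%), K3PO4 (2.5 equiv), toluene, 90 °C
Reagents that add atoms: none
Why: Palladium-catalysed ketone α-arylation (Buchwald–Hartwig enolate arylation): zerovalent palladium inserts into the C8–I bond, the potassium enolate binds and the bulky biaryl phosphine drives reductive elimination; the hindered partners favour mono-arylation and K3PO4 spares the flavone, MOM and benzyl groups.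

**Step 7**
Reactants: 8 the deoxybenzoin from step 6; 9 4-(benzyloxy)benzaldehyde
Product: 10 (E)-1-[2,4-bis(benzyloxy)-6-(methoxymethoxy)phenyl]-3-[4-(benzyloxy)phenyl]-2-{5-(benzyloxy)-2-[4-(benzyloxy)phenyl]-7-(methoxymethoxy)-4-oxo-4H-chromen-8-yl}prop-2-en-1-one
Conditions: 9 (1.5 equiv), piperidine (0.5 equiv), AcOH (0.5 equiv), toluene, reflux, Dean–Stark
Reagents that add atoms: none
Why: Knoevenagel-type (Claisen–Schmidt) condensation of the doubly activated CH2 through the piperidinium iminium ion of 9 with azeotropic water removal; reversible amine addition equilibrates the alkene to the E isomer (aroyl trans to the 4-benzyloxyphenyl group), and with no free ortho-OH no cyclisation can occur.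

**Step 8**
Reactants: 10 the bis-MOM chalcone from step 7
Product: 12 (E)-1-[2,4-bis(benzyloxy)-6-hydroxyphenyl]-3-[4-(benzyloxy)phenyl]-2-{5-(benzyloxy)-2-[4-(benzyloxy)phenyl]-7-hydroxy-4-oxo-4H-chromen-8-yl}prop-2-en-1-one, via bis(trimethylsilyl) ether 11 (not isolated)
Conditions: Me3SiOTf (4.5 equiv), 2,2'-bipyridyl (6 equiv), CH2Cl2, 0 °C to rt; then H2O, rt
Reagents that add atoms: none
Why: Me3SiOTf/2,2'-bipyridyl cleavage of aryl MOM ethers runs through the aryl silyl ethers under non-acidic, non-basic conditions, so the benzyl ethers, enone and flavone are untouched and neither acid-induced benzofuran formation nor base-induced ring closure is triggered.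

**Step 9**
Reactants: 12 the dihydroxy chalcone from step 8
Product: 13 (E)-1-[2,4-bis(benzyloxy)-6-hydroxyphenyl]-3-[4-(benzyloxy)phenyl]-2-{5-(benzyloxy)-2-[4-(benzyloxy)phenyl]-4-oxo-7-[(2,2,2-trichloroethoxy)sulfonyloxy]-4H-chromen-8-yl}prop-2-en-1-one
Conditions: Cl3CCH2OSO2Cl (1.2 equiv), Et3N (1.3 equiv), DMAP (0.2 equiv), THF, −20 °C, 1 h
Reagents that add atoms: 2,2,2-trichloroethyl chlorosulfate, ClS(=O)(=O)OCC(Cl)(Cl)Cl
Why: Sulfuryl transfer (sulfation through the DMAP adduct of the chlorosulfate) occurs at the acidic, non-chelated 7''-OH; the 2'-OH is deactivated by its hydrogen bond to the ketone, and low temperature and short time keep amine-induced cyclisation negligible.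

**Step 10**
Reactants: 13 the 2'-hydroxychalcone trichloroethyl sulfate from step 9
Product: 15 (2R,3S)-5,7-bis(benzyloxy)-2-[4-(benzyloxy)phenyl]-3-{5-(benzyloxy)-2-[4-(benzyloxy)phenyl]-4-oxo-7-[(2,2,2-trichloroethoxy)sulfonyloxy]-4H-chromen-8-yl}chroman-4-one, via cis-(2R,3R) epimer 14 (not isolated)
Conditions: N-[3,5-bis(trifluoromethyl)phenyl]squaramide of 9-amino-9-deoxy-epi-quinine or 9-amino-9-deoxy-epi-quinidine (10 mol%, the pseudo-enantiomer that delivers 2R), toluene–CH2Cl2 4:1, −10 °C, 48 h; then rt, 12 h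
Reagents that add atoms: none
Why: Proposed new method: enantioselective 6-endo-trig oxa-Michael closure of an α-aryl-2'-hydroxychalcone that carries no activating ester, in which the quinuclidine nitrogen deprotonates the chelated 2'-OH, the squaramide NH groups hold the enone carbonyl, and the ion-paired phenoxide adds to the Cβ face that gives 2R (O1–C2 bond), after which the same amine epimerises the acidic benzylic C3–H of kinetic epimer 14 faster than retro-oxa-Michael opening, so C3 settles as the thermodynamic 2,3-trans (3S, both aryl groups pseudo-equatorial) while C2 stays kinetically fixed; the closest known reaction type is the cinchona thiourea/squaramide-catalysed oxa-Michael cyclisation of alkylidene β-ketoester chalcones to flavanones, and one calibration run settles the choice of pseudo-enantiomer.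

**Step 11**
Reactants: 15 the protected (2R,3S)-flavanone from step 10
Product: 17 (2R,3S)-5,7-dihydroxy-2-(4-hydroxyphenyl)-3-[5-hydroxy-2-(4-hydroxyphenyl)-4-oxo-7-(sulfooxy)-4H-chromen-8-yl]chroman-4-one (CNP0271389.1), via ammonium sulfate salt 16 (not isolated)
Conditions: H2 (1 atm), 10% Pd/C, HCO2NH4 (10 equiv), MeOH–THF 1:1, rt; filter; then aq HCl (1.0 equiv), 0 °C, C18 desalting
Reagents that add atoms: none
Why: Hydrogenolysis of the five benzyl ethers and reductive β-elimination of the trichloroethyl group (Pd/C, formate) occur together under neutral, non-enolising conditions that leave the aryl sulfate S–O bonds, the flavone and both stereocentres intact; one equivalent of HCl then protonates the ammonium salt to the hydrogen sulfate.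

**Compound list**
1 | apigenin (5,7-dihydroxy-2-(4-hydroxyphenyl)-4H-chromen-4-one) | O=c1cc(-c2ccc(O)cc2)oc2cc(O)cc(O)c12 | starting material
2 | 5-hydroxy-2-(4-hydroxyphenyl)-7-(methoxymethoxy)-4H-chromen-4-one | O=c1cc(-c2ccc(O)cc2)oc2cc(OCOC)cc(O)c12 | intermediate
3 | 5-(benzyloxy)-2-[4-(benzyloxy)phenyl]-7-(methoxymethoxy)-4H-chromen-4-one | O=c1cc(-c2ccc(OCc3ccccc3)cc2)oc2cc(OCOC)cc(OCc3ccccc3)c12 | intermediate
4 | 5-(benzyloxy)-2-[4-(benzyloxy)phenyl]-8-iodo-7-(methoxymethoxy)-4H-chromen-4-one | O=c1cc(-c2ccc(OCc3ccccc3)cc2)oc2c(I)c(OCOC)cc(OCc3ccccc3)c12 | intermediate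
5 | 1-(2,4,6-trihydroxyphenyl)ethan-1-one (phloracetophenone) | CC(=O)c1c(O)cc(O)cc1O | starting material
6 | 1-[2,4-bis(benzyloxy)-6-hydroxyphenyl]ethan-1-one | CC(=O)c1c(O)cc(OCc2ccccc2)cc1OCc1ccccc1 | intermediate
7 | 1-[2,4-bis(benzyloxy)-6-(methoxymethoxy)phenyl]ethan-1-one | CC(=O)c1c(OCOC)cc(OCc2ccccc2)cc1OCc1ccccc1 | intermediate
8 | 5-(benzyloxy)-2-[4-(benzyloxy)phenyl]-8-{2-[2,4-bis(benzyloxy)-6-(methoxymethoxy)phenyl]-2-oxoethyl}-7-(methoxymethoxy)-4H-chromen-4-one | O=C(Cc1c(OCOC)cc(OCc2ccccc2)c2c(=O)cc(-c3ccc(OCc4ccccc4)cc3)oc12)c1c(OCOC)cc(OCc2ccccc2)cc1OCc1ccccc1 | intermediate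
9 | 4-(benzyloxy)benzaldehyde | O=Cc1ccc(OCc2ccccc2)cc1 | starting material
10 | (E)-1-[2,4-bis(benzyloxy)-6-(methoxymethoxy)phenyl]-3-[4-(benzyloxy)phenyl]-2-{5-(benzyloxy)-2-[4-(benzyloxy)phenyl]-7-(methoxymethoxy)-4-oxo-4H-chromen-8-yl}prop-2-en-1-one | O=C(c1c(OCOC)cc(OCc2ccccc2)cc1OCc1ccccc1)/C(=C/c1ccc(OCc2ccccc2)cc1)c1c(OCOC)cc(OCc2ccccc2)c2c(=O)cc(-c3ccc(OCc4ccccc4)cc3)oc12 | intermediate
11 | bis(trimethylsilyl) ether of 12 (silyl groups on O2' and O7'') | O=C(c1c(O[Si](C)(C)C)cc(OCc2ccccc2)cc1OCc1ccccc1)/C(=C/c1ccc(OCc2ccccc2)cc1)c1c(O[Si](C)(C)C)cc(OCc2ccccc2)c2c(=O)cc(-c3ccc(OCc4ccccc4)cc3)oc12 | intermediate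
12 | (E)-1-[2,4-bis(benzyloxy)-6-hydroxyphenyl]-3-[4-(benzyloxy)phenyl]-2-{5-(benzyloxy)-2-[4-(benzyloxy)phenyl]-7-hydroxy-4-oxo-4H-chromen-8-yl}prop-2-en-1-one | O=C(c1c(O)cc(OCc2ccccc2)cc1OCc1ccccc1)/C(=C/c1ccc(OCc2ccccc2)cc1)c1c(O)cc(OCc2ccccc2)c2c(=O)cc(-c3ccc(OCc4ccccc4)cc3)oc12 | intermediate
13 | (E)-1-[2,4-bis(benzyloxy)-6-hydroxyphenyl]-3-[4-(benzyloxy)phenyl]-2-{5-(benzyloxy)-2-[4-(benzyloxy)phenyl]-4-oxo-7-[(2,2,2-trichloroethoxy)sulfonyloxy]-4H-chromen-8-yl}prop-2-en-1-one | O=C(c1c(O)cc(OCc2ccccc2)cc1OCc1ccccc1)/C(=C/c1ccc(OCc2ccccc2)cc1)c1c(OS(=O)(=O)OCC(Cl)(Cl)Cl)cc(OCc2ccccc2)c2c(=O)cc(-c3ccc(OCc4ccccc4)cc3)oc12 | intermediate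
14 | (2R,3R)-cis epimer of 15 | O=C1c2c(OCc3ccccc3)cc(OCc3ccccc3)cc2O[C@@H](c2ccc(OCc3ccccc3)cc2)[C@H]1c1c(OS(=O)(=O)OCC(Cl)(Cl)Cl)cc(OCc2ccccc2)c2c(=O)cc(-c3ccc(OCc4ccccc4)cc3)oc12 | intermediate
15 | (2R,3S)-5,7-bis(benzyloxy)-2-[4-(benzyloxy)phenyl]-3-{5-(benzyloxy)-2-[4-(benzyloxy)phenyl]-4-oxo-7-[(2,2,2-trichloroethoxy)sulfonyloxy]-4H-chromen-8-yl}chroman-4-one | O=C1c2c(OCc3ccccc3)cc(OCc3ccccc3)cc2O[C@@H](c2ccc(OCc3ccccc3)cc2)[C@@H]1c1c(OS(=O)(=O)OCC(Cl)(Cl)Cl)cc(OCc2ccccc2)c2c(=O)cc(-c3ccc(OCc4ccccc4)cc3)oc12 | intermediate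
16 | ammonium salt of the target sulfate | [NH4+].O=C1c2c(O)cc(O)cc2O[C@@H](c2ccc(O)cc2)[C@@H]1c1c(OS(=O)(=O)[O-])cc(O)c2c(=O)cc(-c3ccc(O)cc3)oc12 | intermediate
17 | (2R,3S)-5,7-dihydroxy-2-(4-hydroxyphenyl)-3-[5-hydroxy-2-(4-hydroxyphenyl)-4-oxo-7-(sulfooxy)-4H-chromen-8-yl]chroman-4-one | O=C1c2c(O)cc(O)cc2O[C@@H](c2ccc(O)cc2)[C@@H]1c1c(OS(=O)(=O)O)cc(O)c2c(=O)cc(-c3ccc(O)cc3)oc12 | target

**Step count**
Total: 11 steps. Longest linear sequence: 9 steps (steps 1, 2, 3, 6, 7, 8, 9, 10, 11).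

**Three steps most likely to fail**

Step 10 (the proposed cyclisation). The hindered, electron-rich enone may react slowly, a racemic background closure may compete, and prolonged exposure to base could erode C2 through ring opening. Fallback with known chemistry, setting out from 13: treatment with Et3N in CH2Cl2 at 40 °C (the classical amine-mediated closure of α-aryl-2'-hydroxychalcones to 2,3-trans-diarylchromanones) gives the racemic trans flavanone, that is 15 together with its (2S,3R) enantiomer F5. Preparative chiral SFC on an amylose tris(3,5-dimethylphenylcarbamate) phase separates the two. F5 is re-racemised by the same base (ring opening and re-closure) and recycled. The route is rejoined at 15.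

Step 6 (α-arylation of two doubly ortho-substituted partners). Oxidative addition into the electron-rich, flanked C8–I bond and the crowded reductive elimination may be slow, leading to hydrodeiodination. Fallback with reversed polarity, setting out from 4 and 7: Miyaura borylation of 4 (B2pin2, PdCl2(dppf), KOAc, dioxane, 90 °C) gives the 8-pinacolboronate F1. Ketone 7 is brominated through its lithium enolate (LiN(SiMe3)2, THF, −78 °C, then NBS) to the α-bromo ketone F2. Suzuki–Miyaura coupling of F1 with F2 (Pd(PPh3)4, K3PO4, THF–H2O, 60 °C) rejoins the route at 8.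

Step 7 (condensation at a CH2 flanked by two 2,6-disubstituted aryl units). The thermodynamic Knoevenagel may stall, or piperidine may attack the flavone C2. Fallback by stepwise kinetic aldol addition and elimination, setting out from 8: deprotonation with LiN(SiMe3)2 in THF at −78 °C and addition of 9 gives the β-hydroxy ketone F3. Mesylation (MsCl, Et3N, CH2Cl2, 0 °C) gives its mesylate F4, which is eliminated in the same flask with DBU at rt (E1cB) to rejoin the route at 10.

**Further compounds**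
F1 | step 6 | 5-(benzyloxy)-2-[4-(benzyloxy)phenyl]-7-(methoxymethoxy)-8-(4,4,5,5-tetramethyl-1,3,2-dioxaborolan-2-yl)-4H-chromen-4-one | O=c1cc(-c2ccc(OCc3ccccc3)cc2)oc2c(B3OC(C)(C)C(C)(C)O3)c(OCOC)cc(OCc3ccccc3)c12
F2 | step 6 | 1-[2,4-bis(benzyloxy)-6-(methoxymethoxy)phenyl]-2-bromoethan-1-one | O=C(CBr)c1c(OCOC)cc(OCc2ccccc2)cc1OCc1ccccc1
F3 | step 7 | 1-[2,4-bis(benzyloxy)-6-(methoxymethoxy)phenyl]-3-[4-(benzyloxy)phenyl]-2-{5-(benzyloxy)-2-[4-(benzyloxy)phenyl]-7-(methoxymethoxy)-4-oxo-4H-chromen-8-yl}-3-hydroxypropan-1-one (racemic mixture of syn and anti diastereomers, stereocentres unassigned) | OC(c1ccc(OCc2ccccc2)cc1)C(C(=O)c1c(OCOC)cc(OCc2ccccc2)cc1OCc1ccccc1)c1c(OCOC)cc(OCc2ccccc2)c2c(=O)cc(-c3ccc(OCc4ccccc4)cc3)oc12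
F4 | step 7 | methanesulfonate ester of F3 (same unassigned stereocentres) | CS(=O)(=O)OC(c1ccc(OCc2ccccc2)cc1)C(C(=O)c1c(OCOC)cc(OCc2ccccc2)cc1OCc1ccccc1)c1c(OCOC)cc(OCc2ccccc2)c2c(=O)cc(-c3ccc(OCc4ccccc4)cc3)oc12
F5 | step 10 | (2S,3R)-5,7-bis(benzyloxy)-2-[4-(benzyloxy)phenyl]-3-{5-(benzyloxy)-2-[4-(benzyloxy)phenyl]-4-oxo-7-[(2,2,2-trichloroethoxy)sulfonyloxy]-4H-chromen-8-yl}chroman-4-one (enantiomer of 15) | O=C1c2c(OCc3ccccc3)cc(OCc3ccccc3)cc2O[C@H](c2ccc(OCc3ccccc3)cc2)[C@H]1c1c(OS(=O)(=O)OCC(Cl)(Cl)Cl)cc(OCc2ccccc2)c2c(=O)cc(-c3ccc(OCc4ccccc4)cc3)oc12
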